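## Structural features

The target is a C20 gibberellane diacid made of four carbocycles: cyclohexane ring A (C1, C2, C3, C4, C5, C10), cyclopentane ring B (C5, C6, C8, C9, C10), cyclohexanone ring C (C8, C9, C11, C12, C13, C14) and methylenecyclopentane ring D (C8, C14, C13, C16, C15). Rings A and B are trans-fused at C5–C10, rings B and C share C8–C9, and rings C and D form a bicyclo[3.2.1]octanone whose bridgeheads are the quaternary C8 (common to rings B, C and D) and C13. There are eight stereocentres; seven are contiguous (C3, C4, C5, C6, C8, C9, C10) and C13 is tied to C8 through the bridge. C4, C8 and C10 are quaternary, and the C19 carboxyl on C4 and the C20 methyl on C10 are 1,3-diaxial. The fragile points are these: the exocyclic C16=C17 alkene, which acid can move into ring D and which is β,γ to the C12 ketone (only the bridgehead position of C13 keeps it out of conjugation); the axial 3β-hydroxyl β to the C19 carbonyl, which epimerises by retro-aldol in base; the hindered axial C19 carboxyl, whose simple esters resist saponification; and C6, which becomes epimerisable once C7 is a carbonyl. The real difficulty is the congested centre: the C8/C9/C10 array, the bridged ketone, and the need to tell apart the two carbon arms on C8 relative to C13. The key step uses three facts: C11 is α to the C12 ketone, C9 and C10 are vicinal, and C5 is β to the C19 carbonyl. A radical at C11 can therefore be relayed through a C9=C10 alkene into a C4=C5 enoate, closing ring C and then ring B on a monocyclic ring D precursor.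

## Logic of the disconnections

29 is traced back through 28, 27 and 26 without cutting a C–C bond: the C19 acid is masked as a tert-butyl ester, the C12 ketone as a dioxolane, and the C7 acid as a silylated primary alcohol. The C7 carboxyl is therefore made by oxidation and the C19 carboxyl by acidolysis, so no step exposes the 3β-hydroxy ester to base. The demand is an acid treatment mild enough for C16=C17.

26 comes from 25 by cutting C3–H. The forward step needs a bulky hydride that attacks C3 along the equatorial line to give the axial alcohol.

25 comes from 23 (through 24) by cutting C4–C18 and C3–C4, which removes ring A and a quaternary centre and leaves a 1,7-diester. Such a diester can close in two ways, so C19 is carried as a tert-butyl ester and C3 as a methyl ester. Only C4 can then act as the nucleophile, and the methylation must occur anti to the axial C20 methyl.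

23 comes from 22 by removing the ketal. The ketal is required because a free C12 ketone would enolise at C11 and acylate with the C3 ester, and would be reduced in the C3 reduction.

22 comes from 21 by cutting C9–C11 and C5–C10. This is the key disconnection: two rings and three stereocentres (C9, C10, C5) are removed at once and a monocyclic ring D with two alkenyl arms on C8 remains. The forward step needs the C13 acyl and the C9 arm cis on ring D, a 6-exo closure faster than reduction, and facial control at C9 and C10.

21 comes from 20 and 20 from 19 by cutting C11–halogen and C11–C12. The one-carbon unit is added last, as a carbenoid to a Weinreb amide, because the halomethyl ketone is the most fragile function (C13 is then both α to a ketone and allylic). The demand is chemoselectivity over the two esters.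

19 comes from 18 and 4 by cutting C4=C5. The enoate is installed only after every step that involves an enolate or a free C9 hydroxyl, which would add to it. The demand is selective metathesis of the one monosubstituted alkene.

18 comes from 15 and 16 (through 17) by cutting C1–C2, and 15 comes from 13 and 14 by cutting C9–C10. The whole C9 arm is thus assembled from two commercial pieces on a non-enolisable aldehyde. The demands are addition to the aldehyde in the presence of the Weinreb amide and an E-selective [3,3] shift (the geometry is in fact irrelevant later).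

13 comes from 12 and 12 from 11 by restoring the C12–O–C9 lactone. In 11 the C13 acyl and C9 are held cis by the ring and C13 is a bridgehead, so it can neither epimerise nor let the alkene migrate.

11 comes from 10 by cutting C13–C16, which opens ring D. A [3+2] cycloaddition of the parent trimethylenemethane unit is not used here, because it would place CH2 groups on both sides of C16, whereas C13 must carry the acyl group. The forward step needs the enolate carbon C13 to couple with the bromoalkene across the δ-lactone; the tether then fixes C13 relative to C8.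

10 comes from 9, 9 from 8 and 8 from 7 by exchanging the δ-lactone (C12 carbonyl, C9 oxygen) for a γ-lactone (C9 carbonyl, C7 oxygen). No C–C bond is cut. The demand is reduction of a lactone beside a tert-butyl ester and closure of the six-membered lactone in preference to the seven-membered one.

7 comes from 5 and 6, and 5 from 3 and 4, by cutting C8–C15 and C8–C14. The quaternary C8 is built by two successive enolate reactions, each anti to the C6 substituent, so the order of introduction fixes the configuration of C8 relative to C6.

3 comes from 1 and 2 by cutting C5–C6. This catalytic asymmetric conjugate addition is the only source of absolute configuration.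

## Other disconnections considered

Alternative 1: The cut is C9–C10 (ring B), with ring C present as a 4,4-disubstituted cyclohexadienone in which C8 is not yet stereogenic (dienone A2). In the forward step Fe(acac)3 and PhSiH3 would transfer hydrogen to the C10 methylene, and the tertiary C10 radical would add 5-exo to C9 of one enone arm to give the tricyclic enone A1.
- In favour: ring A arrives complete with C3, C4 and C5 set, so there is no Dieckmann regiochemistry and no C4 methylation to control. The step is catalytic in iron and free of tin, and C8 need not be made as a stereocentre beforehand. On these points the alternative is better than the chosen plan.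
- Against: only one ring is formed. The choice between the two enone arms, which sets C8 and C9, rests on the single adjacent centre C6. Ring D and C13 are still missing in A1 and need conjugate reduction, enolate trapping and an alkyne carbocyclisation.
- Comparison: both plans close ring B with the same tertiary C10 radical in a 5-exo mode. In A2 this radical is held in ring A, so its facial choice is better defined; this too is a point in favour of the alternative. The chosen plan forms two rings and three stereocentres in one step and leaves only ring A, which is closed by standard polar chemistry. Overall length should be similar, with more late-stage risk in the alternative because the bridged ring comes last.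

Alternative 2: The cut is C12–C13 (ring C) at the end of the synthesis. The C12 acyl radical from phenyl selenoester A4 would add 6-exo to C13 of a spiro cyclopentene, and the C16 radical would expel Bu3Sn from C17 to leave the exocyclic methylene, giving the protected target A3.
- In favour: the ketone, the bridge and the methylene appear in one step. The chain is carried by the expelled stannyl radical, so no hydride competes with cyclisation; this is better than the chosen plan. The geometry of the bridge leaves only one possible configuration at C13, which is equal to the chosen plan. Only deprotection follows the key step, so the sequence after it is shorter.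
- Against: A4 needs rings A and B, a spiro quaternary C8 whose configuration is defined only by the position of the ring D alkene, and an acid-labile allylstannane carried through late steps. The nucleophilic acyl radical meets an electron-rich alkene, which is a polarity mismatch that the chosen plan avoids. Both hindered methyl esters of A3 must be cleaved beside the 3-oxygen function.
- Comparison: the burden shifts from after the key step to before it. The chosen plan builds its precursor from a simple lactone.

Alternative 3: The cuts are C5–C6 (ring B) and C3–C4 (ring A). KOt-Bu would form the C6 ester enolate of triester A6, which adds 5-exo to C5 of the enoate; the C4 enolate so formed attacks the C3 ester to give the enolised keto ester A5.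
- In favour: the step is anionic and free of tin, and it forms two rings and two bonds, equal to the chosen plan. The enolate is born at C4, so the Dieckmann regiochemistry is unambiguous; this is better than the chosen plan, which needs a tert-butyl ester for that purpose. C7 is already at the acid level, which saves two steps after the key step.
- Against: A6 must already contain the bicyclo[3.2.1]octane and an acyclic quaternary C10 of defined configuration bearing three different chains, for which no controlled construction is evident. The Michael acceptor carbon C5 is neopentyl. The two methyl esters of the product must be hydrolysed at the end, with the attendant retro-aldol risk.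
- Comparison: the chosen plan creates C10 and the bridged ring in the key step itself. The alternative leaves both to earlier, harder steps and gains a shorter end-game.

Key step: step 15

Remark on the chemistry: the ligand antipode in step 1 is chosen by analogy with the facial sense known for cyclic enones and would be exchanged if the sign of rotation of 3 showed the opposite sense. The E geometry of C9=C10 in 18 to 21 is of no consequence because C10 becomes a planar radical.

## Steps

Step 1
Reactants: 1 furan-2(5H)-one; 2 potassium vinyltrifluoroborate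
Product: 3 (4R)-4-ethenyloxolan-2-one
Conditions: [Rh(cod)2]BF4 (3 mol %), (R)-BINAP (3.3 mol %), toluene/H2O 10:1, 90 °C
Reagents that add atoms: none
Why: Hayashi–Miyaura asymmetric 1,4-addition of an alkenylboron reagent to an unsaturated lactone; the chiral bisphosphine–alkenylrhodium species selects one face at C6 (gibberellane numbering), and this is the only source of absolute configuration in the route.

Step 2
Reactants: 3 (4R)-4-ethenyloxolan-2-one; 4 tert-butyl prop-2-enoate
Product: 5 tert-butyl 3-[(3S,4S)-4-ethenyl-2-oxooxolan-3-yl]propanoate (3,4-trans)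
Conditions: LiN(i-Pr)2, THF, −78 °C; 4 (1.0 equiv), −78 °C; aq. NH4Cl
Reagents that add atoms: none
Why: Michael addition of the lactone lithium enolate to the acrylate at low temperature; the acceptor approaches C8 anti to the ethenyl group, and this centre is in any case re-formed in step 3.

Step 3
Reactants: 5 tert-butyl 3-[(3S,4S)-4-ethenyl-2-oxooxolan-3-yl]propanoate; 6 2,3-dibromoprop-1-ene
Product: 7 tert-butyl 3-[(3S,4S)-3-(2-bromoprop-2-en-1-yl)-4-ethenyl-2-oxooxolan-3-yl]propanoate (bromoallyl trans to ethenyl)
Conditions: LiN(SiMe3)2 (1.1 equiv), THF, −78 °C; 6, −78 → −30 °C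
Reagents that add atoms: none
Why: Enolate alkylation with a reactive allylic bromide; the weaker silylamide base deprotonates the more acidic lactone α-position in preference to the tert-butyl ester α-CH2. The electrophile again enters anti to the ethenyl group, so C15 ends trans and C14 cis to it, which is the C8 configuration of the target.

Step 4
Reactants: 7 tert-butyl 3-[(3S,4S)-3-(2-bromoprop-2-en-1-yl)-4-ethenyl-2-oxooxolan-3-yl]propanoate
Product: 8 tert-butyl (4S,5S)-4-(2-bromoprop-2-en-1-yl)-4,5-bis(hydroxymethyl)hept-6-enoate
Conditions: LiBH4, THF, 0 °C → rt; aqueous work-up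
Reagents that add atoms: none
Why: Chemoselective hydride reduction: LiBH4 opens lactones to diols much faster than it touches tert-butyl esters, and the alkenyl bromide and alkene are inert.

Step 5
Reactants: 8 tert-butyl (4S,5S)-4-(2-bromoprop-2-en-1-yl)-4,5-bis(hydroxymethyl)hept-6-enoate
Product: 9 (5S)-5-(2-bromoprop-2-en-1-yl)-5-[(2S)-1-hydroxybut-3-en-2-yl]oxan-2-one
Conditions: p-TsOH·H2O (0.1 equiv), toluene, 80 °C
Reagents that add atoms: none
Why: Acid-catalysed lactonisation with loss of isobutene from the tert-butyl ester; the C9 hydroxyl closes the six-membered lactone, whereas the C7 hydroxyl would have to form a seven-membered ring.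

Step 6
Reactants: 9 (5S)-5-(2-bromoprop-2-en-1-yl)-5-[(2S)-1-hydroxybut-3-en-2-yl]oxan-2-one
Product: 10 (5S)-5-(2-bromoprop-2-en-1-yl)-5-[(2S)-1-{[tert-butyl(dimethyl)silyl]oxy}but-3-en-2-yl]oxan-2-one
Conditions: TBSCl, imidazole, DMF, rt
Reagents that add atoms: tert-butyldimethylsilyl chloride, CC(C)(C)[Si](C)(C)Cl
Why: Standard silylation of the free primary C7 alcohol; the silyl ether survives every step up to step 19.

Step 7
Reactants: 10 (5S)-5-(2-bromoprop-2-en-1-yl)-5-[(2S)-1-{[tert-butyl(dimethyl)silyl]oxy}but-3-en-2-yl]oxan-2-one
Product: 11 (1R,5S)-5-[(2S)-1-{[tert-butyl(dimethyl)silyl]oxy}but-3-en-2-yl]-7-methylidene-3-oxabicyclo[3.2.1]octan-2-one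
Conditions: LiN(SiMe3)2 (1.2 equiv), THF, −78 °C; Pd2(dba)3 (5 mol %), P(t-Bu)3 (12 mol %), toluene, 25 → 50 °C
Reagents that add atoms: none
Why: Palladium-catalysed intramolecular α-alkenylation of an ester-type enolate with an alkenyl bromide closes ring D (C13–C16) and leaves the exocyclic methylene. Because C12 is tied to C9 through the lactone, C13 can bond to C16 only so that C12 and C9 are cis on ring D; this sets C13 and places it at a bridgehead where it can neither epimerise nor let the alkene migrate.

Step 8
Reactants: 11 (1R,5S)-5-[(2S)-1-{[tert-butyl(dimethyl)silyl]oxy}but-3-en-2-yl]-7-methylidene-3-oxabicyclo[3.2.1]octan-2-one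
Product: 12 (1R,4S)-4-[(2S)-1-{[tert-butyl(dimethyl)silyl]oxy}but-3-en-2-yl]-4-(hydroxymethyl)-N-methoxy-N-methyl-2-methylidenecyclopentane-1-carboxamide
Conditions: MeNHOMe·HCl, AlMe3, CH2Cl2, 0 °C → rt; cold 1 M HCl work-up
Reagents that add atoms: N,O-dimethylhydroxylamine hydrochloride, CNOC.Cl
Why: Weinreb aminolysis of a lactone by an aluminium amide; the reagent is Lewis acidic and not basic enough to enolise C13, so the cis relationship fixed in step 7 is kept.

Step 9
Reactants: 12 (1R,4S)-4-[(2S)-1-{[tert-butyl(dimethyl)silyl]oxy}but-3-en-2-yl]-4-(hydroxymethyl)-N-methoxy-N-methyl-2-methylidenecyclopentane-1-carboxamide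
Product: 13 (1R,4S)-4-[(2S)-1-{[tert-butyl(dimethyl)silyl]oxy}but-3-en-2-yl]-4-formyl-N-methoxy-N-methyl-2-methylidenecyclopentane-1-carboxamide
Conditions: n-Pr4N[RuO4] (5 mol %), N-methylmorpholine N-oxide, 4 Å MS, CH2Cl2, rt
Reagents that add atoms: none
Why: Ley–Griffith oxidation of the neopentyl primary alcohol under neutral conditions; the C9 aldehyde has no α-hydrogen, and immediate oxidation prevents re-lactonisation.

Step 10
Reactants: 13 (1R,4S)-4-[(2S)-1-{[tert-butyl(dimethyl)silyl]oxy}but-3-en-2-yl]-4-formyl-N-methoxy-N-methyl-2-methylidenecyclopentane-1-carboxamide; 14 2-bromoprop-1-ene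
Product: 15 (1R,4S)-4-[(2S)-1-{[tert-butyl(dimethyl)silyl]oxy}but-3-en-2-yl]-4-(1-hydroxy-2-methylprop-2-en-1-yl)-N-methoxy-N-methyl-2-methylidenecyclopentane-1-carboxamide (both C9 carbinol epimers)
Conditions: CrCl2 (4 equiv), NiCl2 (1 mol %), DMF, rt
Reagents that add atoms: none
Why: Nozaki–Hiyama–Kishi addition forms C9–C10; the alkenylchromium reagent adds to aldehydes only and leaves the Weinreb amide alone. The carbinol centre disappears in step 11, so both epimers are carried on.

Step 11
Reactants: 15 (1R,4S)-4-[(2S)-1-{[tert-butyl(dimethyl)silyl]oxy}but-3-en-2-yl]-4-(1-hydroxy-2-methylprop-2-en-1-yl)-N-methoxy-N-methyl-2-methylidenecyclopentane-1-carboxamide; 16 trimethyl orthoacetate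
Product: 18 methyl (4E)-5-{(1R,3R)-1-[(2S)-1-{[tert-butyl(dimethyl)silyl]oxy}but-3-en-2-yl]-3-[methoxy(methyl)carbamoyl]-4-methylidenecyclopentyl}-4-methylpent-4-enoate, via ketene acetal 17 (not isolated)
Conditions: 16 (excess), EtCO2H (cat.), xylene, 135 °C, MeOH distilled off
Reagents that add atoms: none
Why: Johnson–Claisen rearrangement: orthoester exchange and loss of methanol give 17, whose chair [3,3] shift with the bulky C8 group equatorial forms C1–C2 and the E-trisubstituted C9=C10 alkene carrying the C3 methyl ester.

Step 12
Reactants: 18 methyl (4E)-5-{(1R,3R)-1-[(2S)-1-{[tert-butyl(dimethyl)silyl]oxy}but-3-en-2-yl]-3-[methoxy(methyl)carbamoyl]-4-methylidenecyclopentyl}-4-methylpent-4-enoate; 4 tert-butyl prop-2-enoate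
Product: 19 tert-butyl (2E,4S)-5-{[tert-butyl(dimethyl)silyl]oxy}-4-{(1R,3R)-3-[methoxy(methyl)carbamoyl]-1-[(1E)-5-methoxy-2-methyl-5-oxopent-1-en-1-yl]-4-methylidenecyclopentyl}pent-2-enoate
Conditions: second-generation Hoveyda–Grubbs catalyst (5 mol %), 4 (5 equiv), CH2Cl2, 40 °C
Reagents that add atoms: none
Why: Olefin cross-metathesis of the only monosubstituted alkene with an acrylate; the 1,1-disubstituted and trisubstituted alkenes react far more slowly, and the E-enoate is the thermodynamic product.

Step 13
Reactants: 19 tert-butyl (2E,4S)-5-{[tert-butyl(dimethyl)silyl]oxy}-4-{(1R,3R)-3-[methoxy(methyl)carbamoyl]-1-[(1E)-5-methoxy-2-methyl-5-oxopent-1-en-1-yl]-4-methylidenecyclopentyl}pent-2-enoate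
Product: 20 tert-butyl (2E,4S)-5-{[tert-butyl(dimethyl)silyl]oxy}-4-{(1R,3R)-3-(chloroacetyl)-1-[(1E)-5-methoxy-2-methyl-5-oxopent-1-en-1-yl]-4-methylidenecyclopentyl}pent-2-enoate
Conditions: ICH2Cl (2 equiv), MeLi·LiBr (1.8 equiv, added last), THF, −78 °C; aq. NH4Cl
Reagents that add atoms: chloroiodomethane, ClCI
Why: Carbenoid homologation: chloromethyllithium made by iodine–lithium exchange in the presence of the substrate adds to the Weinreb amide and gives a stable chelate that releases the chloromethyl ketone only on work-up. Weinreb amides react faster than esters at −78 °C, and C13 never meets base as a ketone.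

Step 14
Reactants: 20 tert-butyl (2E,4S)-5-{[tert-butyl(dimethyl)silyl]oxy}-4-{(1R,3R)-3-(chloroacetyl)-1-[(1E)-5-methoxy-2-methyl-5-oxopent-1-en-1-yl]-4-methylidenecyclopentyl}pent-2-enoate
Product: 21 tert-butyl (2E,4S)-5-{[tert-butyl(dimethyl)silyl]oxy}-4-{(1R,3R)-3-(iodoacetyl)-1-[(1E)-5-methoxy-2-methyl-5-oxopent-1-en-1-yl]-4-methylidenecyclopentyl}pent-2-enoate (the ring D iodoketone with two alkenyl arms on C8)
Conditions: NaI, acetone, rt, dark; used at once
Reagents that add atoms: sodium iodide, [Na+].[I-]
Why: Finkelstein exchange at an activated α-halo ketone under neutral conditions gives the better radical precursor without touching C13.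

Step 15
Reactants: 21 tert-butyl (2E,4S)-5-{[tert-butyl(dimethyl)silyl]oxy}-4-{(1R,3R)-3-(iodoacetyl)-1-[(1E)-5-methoxy-2-methyl-5-oxopent-1-en-1-yl]-4-methylidenecyclopentyl}pent-2-enoate
Product: 22 tricyclic keto diester of rings B, C and D with ring A open: 12-oxo-16-methylidene bicyclo[3.2.1]octane fused to ring B; C9–H β; C10 with α-CH3 and β-CH2CH2CO2Me; C5 with β-H and α-CH2CO2t-Bu; C6 with β-CH2OTBS
Conditions: Bu3SnH (1.3 equiv) and AIBN (0.2 equiv) by syringe pump over 8 h, benzene (5 mM in 21), 80 °C
Reagents that add atoms: none
Why: Bu3Sn• abstracts iodine from 21 to give the C11 α-keto radical; the closest known reaction type is the tin hydride cascade cyclisation of α-iodo ketones onto alkenes and enoates. Ring C closes by 6-exo-trig attack of this electrophilic radical on C9, the less substituted end of the electron-rich trisubstituted alkene; the cis relationship of the C13 acyl and the C9 arm, fixed in step 7, makes this the only alkene within reach and leads to the bicyclo[3.2.1]octanone. C9 is set in a chair-like transition state in which the C10 terminus lies axial on the forming ring, anti to the C15–C16 bridge and below the sp2 C12, which offers no 1,3-diaxial partner, so that H9 ends syn to C15. Ring B closes by 5-exo-trig addition of the tertiary, nucleophilic C10 radical to C5 of the tert-butyl enoate; this should be much faster than hydrogen transfer at this stannane concentration and than 6-endo attack on the unactivated C16=C17. C5 is set trans to the CH2OTBS group on C6 (chair-like 5-exo transition state with the allylic substituent pseudo-equatorial). C10 is set by rotation of the planar radical so that the longer C1 chain avoids C11 and the incoming C4, which leaves C20 α. The α-ester radical at C4 is then reduced by Bu3SnH and creates no stereocentre. The step needs 6-exo closure to beat premature reduction, which slow addition at high dilution secures, and it needs the two face choices at C9 and C10, which rest on the bridge and on the steric bias described; the alkene geometry plays no part.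

Step 16
Reactants: 22 tricyclic keto diester of rings B, C and D (see step 15)
Product: 23 the 12,12-ethylenedioxy ketal of 22
Conditions: (Me3SiOCH2)2, TMSOTf (5 mol %), CH2Cl2, −78 → −20 °C; pyridine quench
Reagents that add atoms: 1,2-bis(trimethylsilyloxy)ethane, C[Si](C)(C)OCCO[Si](C)(C)C
Why: Noyori ketalisation under aprotic conditions at low temperature, which spares the silyl ether, the tert-butyl ester and the exocyclic alkene. The ketal is needed to block C11 enolisation in step 17 and C12 reduction in step 18.

Step 17
Reactants: 23 the 12,12-ethylenedioxy ketal of 22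
Product: 25 tetracyclic 3-oxo tert-butyl 19-ester with 4β-CH3 and 4α-CO2t-Bu and with C12 ketal and C7 silyl ether, via enolised keto ester 24 (not isolated)
Conditions: KOt-Bu (1.1 equiv), THF, 0 °C → rt; then MeI (1.5 equiv), 0 °C
Reagents that add atoms: iodomethane, CI
Why: Dieckmann condensation followed by C-alkylation in one flask. Only the tert-butyl ester enolate at C4 can close productively onto the C3 methyl ester (six-membered ring A), since attack of C2 on the hindered tert-butyl ester is suppressed. The potassium enolate of 24 is then methylated on the β face, anti to the axial C20 methyl, which puts C18 β and C19 α.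

Step 18
Reactants: 25 tetracyclic 3-oxo tert-butyl 19-ester (C12 ketal, C7 silyl ether)
Product: 26 the corresponding 3β-alcohol (axial hydroxyl, cis to C18)
Conditions: KBH(s-Bu)3 (K-Selectride), THF, −78 → −40 °C; aq. NH4Cl
Reagents that add atoms: none
Why: The bulky trialkylborohydride attacks the C3 ketone along the equatorial trajectory and gives the axial 3β-alcohol; ester, ketal and silyl ether are not reduced, and the cold quench avoids retro-aldol.

Step 19
Reactants: 26 3β-hydroxy tert-butyl 19-ester (C12 ketal, C7 silyl ether)
Product: 27 3β,7-diol tert-butyl 19-ester with C12 ketal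
Conditions: HF·pyridine, pyridine, THF, 0 °C → rt
Reagents that add atoms: none
Why: Buffered fluoride cleavage of the primary silyl ether; the medium is neither basic enough for retro-aldol nor acidic enough for the ketal or the tert-butyl ester.

Step 20
Reactants: 27 3β,7-diol tert-butyl 19-ester with C12 ketal
Product: 28 3β-hydroxy 7-oic acid tert-butyl 19-ester with C12 ketal
Conditions: TEMPO (0.2 equiv), PhI(OAc)2 (2.5 equiv), MeCN/H2O 1:1, rt
Reagents that add atoms: water, O
Why: Oxoammonium oxidation takes the primary alcohol through the aldehyde hydrate to the acid and is slow at the hindered axial secondary 3-hydroxyl; the exocyclic alkene is inert, and C6 keeps its more stable β-substituted configuration.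

Step 21
Reactants: 28 3β-hydroxy 7-oic acid tert-butyl 19-ester with C12 ketal
Product: 29 CNP0197851.1, 3β-hydroxy-12-oxogibberell-16-ene-7,19-dioic acid (4β-CH3, 4α-CO2H, 5β-H, 6β-CO2H, 9β-H, 10α-CH3)
Conditions: TFA/CH2Cl2 1:4, 0 °C; then H2O, THF, rt
Reagents that add atoms: water, O
Why: Acidolysis of the tert-butyl ester by alkyl–oxygen cleavage, then aqueous acid hydrolysis of the dioxolane; no base is used, so the 3β-hydroxy acid cannot undergo retro-aldol.

## Compound list

1 | furan-2(5H)-one | O=C1OCC=C1 | starting material
2 | potassium vinyltrifluoroborate | [K+].C=C[B-](F)(F)F | starting material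
3 | (4R)-4-ethenyloxolan-2-one | C=C[C@@H]1COC(=O)C1 | intermediate
4 | tert-butyl prop-2-enoate | C=CC(=O)OC(C)(C)C | starting material
5 | tert-butyl 3-[(3S,4S)-4-ethenyl-2-oxooxolan-3-yl]propanoate | CC(C)(C)OC(=O)CC[C@@H]1C(=O)OC[C@H]1C=C | intermediate
6 | 2,3-dibromoprop-1-ene | C=C(Br)CBr | starting material
7 | tert-butyl 3-[(3S,4S)-3-(2-bromoprop-2-en-1-yl)-4-ethenyl-2-oxooxolan-3-yl]propanoate | CC(C)(C)OC(=O)CC[C@@]1(CC(Br)=C)C(=O)OC[C@H]1C=C | intermediate
8 | tert-butyl (4S,5S)-4-(2-bromoprop-2-en-1-yl)-4,5-bis(hydroxymethyl)hept-6-enoate | CC(C)(C)OC(=O)CC[C@](CO)(CC(Br)=C)[C@@H](CO)C=C | intermediate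
9 | (5S)-5-(2-bromoprop-2-en-1-yl)-5-[(2S)-1-hydroxybut-3-en-2-yl]oxan-2-one | O=C1CC[C@](CC(Br)=C)([C@@H](CO)C=C)CO1 | intermediate
10 | (5S)-5-(2-bromoprop-2-en-1-yl)-5-[(2S)-1-{[tert-butyl(dimethyl)silyl]oxy}but-3-en-2-yl]oxan-2-one | O=C1CC[C@](CC(Br)=C)([C@@H](CO[Si](C)(C)C(C)(C)C)C=C)CO1 | intermediate
11 | (1R,5S)-5-[(2S)-1-{[tert-butyl(dimethyl)silyl]oxy}but-3-en-2-yl]-7-methylidene-3-oxabicyclo[3.2.1]octan-2-one | C=C1C[C@]2([C@@H](CO[Si](C)(C)C(C)(C)C)C=C)C[C@H]1C(=O)OC2 | intermediate
12 | (1R,4S)-4-[(2S)-1-{[tert-butyl(dimethyl)silyl]oxy}but-3-en-2-yl]-4-(hydroxymethyl)-N-methoxy-N-methyl-2-methylidenecyclopentane-1-carboxamide | C=C1C[C@](CO)([C@@H](CO[Si](C)(C)C(C)(C)C)C=C)C[C@H]1C(=O)N(C)OC | intermediate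
13 | (1R,4S)-4-[(2S)-1-{[tert-butyl(dimethyl)silyl]oxy}but-3-en-2-yl]-4-formyl-N-methoxy-N-methyl-2-methylidenecyclopentane-1-carboxamide | C=C1C[C@](C=O)([C@@H](CO[Si](C)(C)C(C)(C)C)C=C)C[C@H]1C(=O)N(C)OC | intermediate
14 | 2-bromoprop-1-ene | C=C(C)Br | starting material
15 | (1R,4S)-4-[(2S)-1-{[tert-butyl(dimethyl)silyl]oxy}but-3-en-2-yl]-4-(1-hydroxy-2-methylprop-2-en-1-yl)-N-methoxy-N-methyl-2-methylidenecyclopentane-1-carboxamide (C9 carbinol epimers) | C=C1C[C@](C(O)C(C)=C)([C@@H](CO[Si](C)(C)C(C)(C)C)C=C)C[C@H]1C(=O)N(C)OC | intermediate
16 | trimethyl orthoacetate | CC(OC)(OC)OC | starting material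
17 | mixed ketene acetal of 15 (C9–O–C(OMe)=CH2) | C=C1C[C@](C(OC(=C)OC)C(C)=C)([C@@H](CO[Si](C)(C)C(C)(C)C)C=C)C[C@H]1C(=O)N(C)OC | intermediate
18 | methyl (4E)-5-{(1R,3R)-1-[(2S)-1-{[tert-butyl(dimethyl)silyl]oxy}but-3-en-2-yl]-3-[methoxy(methyl)carbamoyl]-4-methylidenecyclopentyl}-4-methylpent-4-enoate | C=C1C[C@](/C=C(\C)CCC(=O)OC)([C@@H](CO[Si](C)(C)C(C)(C)C)C=C)C[C@H]1C(=O)N(C)OC | intermediate
19 | tert-butyl (2E,4S)-5-{[tert-butyl(dimethyl)silyl]oxy}-4-{(1R,3R)-3-[methoxy(methyl)carbamoyl]-1-[(1E)-5-methoxy-2-methyl-5-oxopent-1-en-1-yl]-4-methylidenecyclopentyl}pent-2-enoate | C=C1C[C@](/C=C(\C)CCC(=O)OC)([C@@H](CO[Si](C)(C)C(C)(C)C)/C=C/C(=O)OC(C)(C)C)C[C@H]1C(=O)N(C)OC | intermediate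
20 | chloroacetyl analogue of 19 (C12 chloromethyl ketone) | C=C1C[C@](/C=C(\C)CCC(=O)OC)([C@@H](CO[Si](C)(C)C(C)(C)C)/C=C/C(=O)OC(C)(C)C)C[C@H]1C(=O)CCl | intermediate
21 | iodoacetyl analogue of 19 (ring D iodoketone with two alkenyl arms on C8; precursor of the key step) | C=C1C[C@](/C=C(\C)CCC(=O)OC)([C@@H](CO[Si](C)(C)C(C)(C)C)/C=C/C(=O)OC(C)(C)C)C[C@H]1C(=O)CI | intermediate
22 | tricyclic rings B, C, D keto diester with ring A open (9β-H, 10α-CH3, 10β-CH2CH2CO2Me, 5β-H, 5α-CH2CO2t-Bu, 6β-CH2OTBS) | C=C1C[C@]23C[C@H]1C(=O)C[C@H]2[C@](C)(CCC(=O)OC)[C@@H](CC(=O)OC(C)(C)C)[C@@H]3CO[Si](C)(C)C(C)(C)C | intermediate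
23 | 12,12-ethylenedioxy ketal of 22 | C=C1C[C@]23C[C@H]1C1(OCCO1)C[C@H]2[C@](C)(CCC(=O)OC)[C@@H](CC(=O)OC(C)(C)C)[C@@H]3CO[Si](C)(C)C(C)(C)C | intermediate
24 | tetracyclic enolised 3-oxo tert-butyl 19-ester (C12 ketal, C7 silyl ether) | C=C1C[C@]23C[C@H]1C1(OCCO1)C[C@H]2[C@]1(C)CCC(O)=C(C(=O)OC(C)(C)C)[C@H]1[C@@H]3CO[Si](C)(C)C(C)(C)C | intermediate
25 | tetracyclic 3-oxo tert-butyl 19-ester, 4β-CH3, 4α-CO2t-Bu (C12 ketal, C7 silyl ether) | C=C1C[C@]23C[C@H]1C1(OCCO1)C[C@H]2[C@]1(C)CCC(=O)[C@@](C)(C(=O)OC(C)(C)C)[C@H]1[C@@H]3CO[Si](C)(C)C(C)(C)C | intermediate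
26 | 3β-hydroxy tert-butyl 19-ester (C12 ketal, C7 silyl ether) | C=C1C[C@]23C[C@H]1C1(OCCO1)C[C@H]2[C@]1(C)CC[C@H](O)[C@@](C)(C(=O)OC(C)(C)C)[C@H]1[C@@H]3CO[Si](C)(C)C(C)(C)C | intermediate
27 | 3β,7-diol tert-butyl 19-ester (C12 ketal) | C=C1C[C@]23C[C@H]1C1(OCCO1)C[C@H]2[C@]1(C)CC[C@H](O)[C@@](C)(C(=O)OC(C)(C)C)[C@H]1[C@@H]3CO | intermediate
28 | 3β-hydroxy 7-oic acid tert-butyl 19-ester (C12 ketal) | C=C1C[C@]23C[C@H]1C1(OCCO1)C[C@H]2[C@]1(C)CC[C@H](O)[C@@](C)(C(=O)OC(C)(C)C)[C@H]1[C@@H]3C(=O)O | intermediate
29 | CNP0197851.1, 3β-hydroxy-12-oxogibberell-16-ene-7,19-dioic acid | C=C1C[C@]23C[C@H]1C(=O)C[C@H]2[C@]1(C)CC[C@H](O)[C@@](C)(C(=O)O)[C@H]1[C@@H]3C(=O)O | target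

## Step count and least certain steps

Total: 21 steps. Longest linear sequence: 21 steps (1 to 29); the route is linear, with 2, 4, 6, 14 and 16 added as commercial pieces.

Step 15 (key step). The most likely failure is hydrogen transfer from the stannane to the C11 radical before the slow bridged 6-exo closure, which would give the methyl ketone. The second is incomplete facial control at C9 and C10, because the two faces differ only by the C14 and C15 methylenes and by methyl against a chain. Fallback: starting from 21, the cascade is run as an iodine atom transfer with no hydride present (Bu3SnSnBu3, 10 mol %, sunlamp, benzene, 80 °C). The C11 radical then persists until it cyclises, and the chain ends by iodine transfer to C4, giving the C4 iodide of the tricyclic keto diester F1. A separate brief treatment of F1 with Bu3SnH and AIBN removes the iodine and returns the route to 22.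

Step 7. The most likely failure is that the lithium enolate of the δ-lactone decomposes, or that the alkenylpalladium intermediate inserts into the nearby ethenyl group, before the strained bridged C–C reductive elimination takes place. Fallback: ring D is closed one stage earlier, where no bridge has to form. Starting from 7, the tert-butyl ester enolate (LiN(SiMe3)2, Pd2(dba)3, P(t-Bu)3) is coupled with the bromoalkene to give the spiro methylenecyclopentane ester lactone F2 as C13 epimers. LiBH4 opens the γ-lactone to the ring D diol ester F3. Acid (p-TsOH, toluene, 80 °C) then lactonises only the epimer with C12 cis to C9, giving the bridged hydroxy lactone F4, from which the other epimer is separated. Silylation of F4 with TBSCl returns the route to 11.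

Step 3. The most likely failure is competing deprotonation next to the tert-butyl ester, which would lead to alkylation at C13 instead of C8. Fallback: starting from 5, the ester is cleaved with TFA to the lactone propanoic acid F5. Its carboxylate resists α-deprotonation, so two equivalents of LiN(SiMe3)2 and then 6 give the bromoallylated lactone acid F6. LiBH4 reduces the lactone of F6 but not the carboxylate, and acidification closes the δ-lactone, which returns the route to 9.

Step 13. The most likely failure is attack of the carbenoid on the C3 methyl ester or on the enoate, competing with the Weinreb amide. Fallback: starting from 19, the Weinreb amide alone is reduced with Cp2Zr(H)Cl to the C12 aldehyde F7. An aldehyde is far more electrophilic than either ester, so chloromethyllithium (ICH2Cl, MeLi·LiBr, −78 °C, cold quench) adds to it cleanly to give the C12 chlorohydrin F8. Dess–Martin oxidation of F8 returns the route to 20.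

Step 21. The most likely failure is acid-promoted migration of the C16=C17 double bond into ring D, or addition of the acid to it, during the tert-butyl ester cleavage. Fallback: starting from 28, the ketal is first hydrolysed under weak acid (PPTS, acetone/H2O, 40 °C) to the 12-oxo 7-acid tert-butyl ester F9. The ester of F9 is then cleaved without protic acid through its silyl ester (TMSOTf, 2,6-lutidine, CH2Cl2, 0 °C, then aqueous work-up), which gives 29.

## Further compounds

F1 | step 15 | C4 iodide of the tricyclic keto diester (α-iodo tert-butyl ester, C4 epimers) | C=C1C[C@]23C[C@H]1C(=O)C[C@H]2[C@](C)(CCC(=O)OC)[C@@H](C(I)C(=O)OC(C)(C)C)[C@@H]3CO[Si](C)(C)C(C)(C)C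
F2 | step 7 | spiro methylenecyclopentane ester lactone (C13 epimers) | C=C1C[C@]2(CC1C(=O)OC(C)(C)C)C(=O)OC[C@H]2C=C
F3 | step 7 | ring D diol ester (C13 epimers) | C=C1C[C@@](CO)(CC1C(=O)OC(C)(C)C)[C@@H](CO)C=C
F4 | step 7 | bridged hydroxy lactone (11 without the silyl group) | C=C1C[C@]2([C@@H](CO)C=C)C[C@H]1C(=O)OC2
F5 | step 3 | lactone propanoic acid, 3-[(3S,4S)-4-ethenyl-2-oxooxolan-3-yl]propanoic acid | OC(=O)CC[C@@H]1C(=O)OC[C@H]1C=C
F6 | step 3 | bromoallylated lactone acid | OC(=O)CC[C@@]1(CC(Br)=C)C(=O)OC[C@H]1C=C
F7 | step 13 | C12 aldehyde (formyl analogue of 19) | C=C1C[C@](/C=C(\C)CCC(=O)OC)([C@@H](CO[Si](C)(C)C(C)(C)C)/C=C/C(=O)OC(C)(C)C)C[C@H]1C=O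
F8 | step 13 | C12 chlorohydrin (carbinol epimers) | C=C1C[C@](/C=C(\C)CCC(=O)OC)([C@@H](CO[Si](C)(C)C(C)(C)C)/C=C/C(=O)OC(C)(C)C)C[C@H]1C(O)CCl
F9 | step 21 | 12-oxo 7-acid tert-butyl ester | C=C1C[C@]23C[C@H]1C(=O)C[C@H]2[C@]1(C)CC[C@H](O)[C@@](C)(C(=O)OC(C)(C)C)[C@H]1[C@@H]3C(=O)O
A1 | alternative 1 | tricyclic rings A, B, C enone with silylpropargyl group on C8 | C[Si](C)(C)C#CC[C@]12C=CC(=O)C[C@H]1[C@]1(C)CC[C@H](O[Si](C)(C)C(C)(C)C)[C@@](C)(C(=O)OC)[C@H]1[C@@H]2C(=O)OC
A2 | alternative 1 | cyclohexadienone precursor with C10 exocyclic methylene on ring A | C[Si](C)(C)C#CCC1(C=CC(=O)C=C1)[C@@H](C(=O)OC)[C@H]1C(=C)CC[C@H](O[Si](C)(C)C(C)(C)C)[C@@]1(C)C(=O)OC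
A3 | alternative 2 | target as its 3-silyl ether 7,19-dimethyl ester | C=C1C[C@]23C[C@H]1C(=O)C[C@H]2[C@]1(C)CC[C@H](O[Si](C)(C)C(C)(C)C)[C@@](C)(C(=O)OC)[C@H]1[C@@H]3C(=O)OC
A4 | alternative 2 | spiro cyclopentene allylstannane phenyl selenoester | CCCC[Sn](CCCC)(CCCC)CC1=CC[C@@]2(C1)[C@@H](CC(=O)[Se]c3ccccc3)[C@]1(C)CC[C@H](O[Si](C)(C)C(C)(C)C)[C@@](C)(C(=O)OC)[C@H]1[C@@H]2C(=O)OC
A5 | alternative 3 | tetracyclic enolised 3-oxo 19-ester with C12 ketal | C=C1C[C@]23C[C@H]1C1(OCCO1)C[C@H]2[C@]1(C)CCC(O)=C(C(=O)OC)[C@H]1[C@@H]3C(=O)OC
A6 | alternative 3 | rings C, D ketal triester with acyclic quaternary C10 | C=C1C[C@]2(CC(=O)OC)C[C@H]1C1(OCCO1)C[C@H]2[C@](C)(CCC(=O)OC)/C=C/C(=O)OC
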